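**Plan**

- Retrosynthesis: after removal of six benzyl groups, ring C is opened at O1–C2 and ring A is cut off at C8a–O1 and C4–C4a. This gives a furan-fused flavan acid (C4 as the carboxyl on C3, C2 as a methyl ketal) and 3,5-bis(benzyloxy)benzyne. The acid is cut at C3–flavan C8 and C2–flavan O7 into a (2S)-flavan-7-ol and an aryl 2,3-dioxopropanoate.
- Enabling feature: ring A carries the C4 ketone on C4a and the ketal oxygen O1 on the adjacent C8a, with the C5 oxygen next to C4a. This is an ortho-acyl phenol flanked by an alkoxy group, which is what carboxylate addition and acyl shift on a 3-alkoxyaryne produce.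
- Forward order: flavan rings (from (S)-naringenin), then the furan ring by Friedel–Crafts addition and ketalisation, then ring A joined and ring C closed in one flask, then hydrogenolysis.
- Stereochemistry: flavan C2 comes from (S)-naringenin; C3 is set by a chiral Cu(OTf)2–bis(oxazoline) catalyst in the Friedel–Crafts step; C2 follows from C3 because ring C can only close cis on the furan ring.

Key step: step 13

**Remarks**

- Locants: the chromanone half keeps flavonoid numbering (O1, C2, C3, C4, C4a–C8a, ring B on C2). Atoms of the flavan half are written "flavan C2 … flavan C8a", with ring E on flavan C2. In the furo[2,3-h]chromene names of 12–15, C8 and C9 are the later C2 and C3.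
- Assumption: the methyl ketals 13–15 are drawn as the C2 epimer with methoxy cis to the carboxyl carbon. The other epimer, if present, is carried along, because C2 is ionised and reset in step 13.
- tBu-box is 2,2′-(propane-2,2-diyl)bis(4-tert-butyl-4,5-dihydro-1,3-oxazole).
- Compounds 1, 7 and 16 are purchased. The enantiomeric purity of 1 should be checked, and that of the flavan again at 4.

**Route**

Step 1
Reactants: 1 (S)-naringenin
Product: 2 (2S)-5-hydroxy-7-(methoxymethoxy)-2-[4-(methoxymethoxy)phenyl]chroman-4-one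
Conditions: MOMCl (2.3 equiv), iPr2NEt, CH2Cl2/DMF, 0 °C → rt
Reagents that add atoms: chloromethyl methyl ether, COCCl
Why: O-alkylation (Williamson type) of the two free phenols; the C5 hydroxyl is held in a hydrogen bond to C4=O and stays free, and the mild amine base at low temperature should limit ring opening of the flavanone and thus loss of the C2 configuration.

Step 2
Reactants: 2 (2S)-5-hydroxy-7-(methoxymethoxy)-2-[4-(methoxymethoxy)phenyl]chroman-4-one
Product: 4 (2S)-7-(methoxymethoxy)-2-[4-(methoxymethoxy)phenyl]chroman-5-ol, via ethyl carbonate 3 (not isolated)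
Conditions: ClCO2Et, Et3N, THF, 0 °C; then NaBH4, THF/H2O, 0 °C → rt
Reagents that add atoms: none
Why: Reductive deoxygenation of an ortho-acyl aryl carbonate: hydride reduces C4=O, the alkoxide takes over the carbonate, the phenoxide expels it to an ortho-quinone methide and a second hydride gives the CH2 group; C2 is not involved.

Step 3
Reactants: 4 (2S)-7-(methoxymethoxy)-2-[4-(methoxymethoxy)phenyl]chroman-5-ol
Product: 5 (2S)-5-(benzyloxy)-7-(methoxymethoxy)-2-[4-(methoxymethoxy)phenyl]chromane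
Conditions: BnBr, K2CO3, DMF, rt
Reagents that add atoms: benzyl bromide, BrCc1ccccc1
Why: Williamson etherification of the only free phenol, which is no longer chelated once C4 is a methylene group; the flavan has no base-labile stereocentre.

Step 4
Reactants: 5 (2S)-5-(benzyloxy)-7-(methoxymethoxy)-2-[4-(methoxymethoxy)phenyl]chromane
Product: 6 (2S)-5-(benzyloxy)-2-(4-hydroxyphenyl)chroman-7-ol
Conditions: 3 M HCl, MeOH/THF, 45 °C
Reagents that add atoms: none
Why: Acid-catalysed methanolysis of the two aryl methoxymethyl acetals; methanol traps the methoxymethyl cation, and the benzyl ether and the flavan C2–O bond should be stable to dilute acid at this temperature.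

Step 5
Reactants: 7 1-[4-(benzyloxy)phenyl]ethan-1-one
Product: 8 methyl 3-[4-(benzyloxy)phenyl]-3-oxopropanoate
Conditions: NaH, (MeO)2CO, toluene, reflux; aq. HCl
Reagents that add atoms: dimethyl carbonate, COC(=O)OC
Why: Claisen condensation of the ketone enolate with dimethyl carbonate, driven by deprotonation of the β-keto ester.

Step 6
Reactants: 8 methyl 3-[4-(benzyloxy)phenyl]-3-oxopropanoate
Product: 9 methyl 3-[4-(benzyloxy)phenyl]-2-diazo-3-oxopropanoate
Conditions: p-ABSA, Et3N, MeCN, 0 °C → rt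
Reagents that add atoms: 4-acetamidobenzenesulfonyl azide, CC(=O)Nc1ccc(cc1)S(=O)(=O)N=[N+]=[N-]
Why: Regitz diazo transfer to the activated methylene group.

Step 7
Reactants: 9 methyl 3-[4-(benzyloxy)phenyl]-2-diazo-3-oxopropanoate
Product: 10 methyl 3-[4-(benzyloxy)phenyl]-2,3-dioxopropanoate
Conditions: DMDO, acetone, 0 °C
Reagents that add atoms: dimethyldioxirane, CC1(C)OO1
Why: Oxygen transfer from the dioxirane to the diazo carbon with loss of N2 gives the vicinal tricarbonyl in anhydrous form, as needed for Lewis acid catalysis; diazo oxidation is much faster than attack on the benzyl ether.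

Step 8
Reactants: 6 (2S)-5-(benzyloxy)-2-(4-hydroxyphenyl)chroman-7-ol; 10 methyl 3-[4-(benzyloxy)phenyl]-2,3-dioxopropanoate
Product: 13 methyl (2S,8S,9S)-5-(benzyloxy)-8-[4-(benzyloxy)phenyl]-9-hydroxy-2-(4-hydroxyphenyl)-8-methoxy-3,4,8,9-tetrahydro-2H-furo[2,3-h]chromene-9-carboxylate, via keto phenol 11 (not isolated), via hemiketal 12 (not isolated)
Conditions: Cu(OTf)2 (10 mol %), tBu-box (11 mol %) of the enantiomeric series that gives the (S)-carbinol in 11, 4 Å MS, CH2Cl2/Et2O, −20 °C; silica plug; then CSA (10 mol %), MeOH, 40 °C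
Reagents that add atoms: methanol, CO
Why: Proposed new method: the divalent copper bis(oxazoline) complex should bind the central ketone and the ester carbonyl of 10 as a five-membered chelate (as pyruvates do), which activates the most electrophilic carbonyl and leaves its re face open (O > CO2Me > aroyl), so that flavan C8 of 6 (ortho to the free 7-OH and less hindered than C6 beside the benzyloxy group) adds there and sets C3 as (S) in 11; the 7-OH then adds to the aryl ketone, and mild acid in methanol turns hemiketal 12 into the methyl ketal as the thermodynamic sink without ionising the carbinol flanked by ester and ketal carbon; closest known reactions are the Cu(OTf)2–bis(oxazoline) Friedel–Crafts hydroxyalkylation of electron-rich arenes with glyoxylate and trifluoropyruvate, ene reactions of 2,3-diketo esters under the same catalysts, and the uncatalysed addition of electron-rich arenes to the central carbonyl of vicinal tricarbonyls.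

Step 9
Reactants: 13 methyl (2S,8S,9S)-5-(benzyloxy)-8-[4-(benzyloxy)phenyl]-9-hydroxy-2-(4-hydroxyphenyl)-8-methoxy-3,4,8,9-tetrahydro-2H-furo[2,3-h]chromene-9-carboxylate
Product: 14 methyl (2S,8S,9S)-5,9-bis(benzyloxy)-2,8-bis[4-(benzyloxy)phenyl]-8-methoxy-3,4,8,9-tetrahydro-2H-furo[2,3-h]chromene-9-carboxylate
Conditions: NaH, BnBr, n-Bu4NI (cat.), DMF, 0 °C → rt
Reagents that add atoms: benzyl bromide, BrCc1ccccc1
Why: Williamson etherification of the phenoxide and of the tertiary alkoxide (acidified by the α-ester, no enolisable or eliminable position nearby); benzyl bromide is present before the base so that the ring E phenoxide is capped at once and cannot open the flavan through a quinone methide.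

Step 10
Reactants: 14 methyl (2S,8S,9S)-5,9-bis(benzyloxy)-2,8-bis[4-(benzyloxy)phenyl]-8-methoxy-3,4,8,9-tetrahydro-2H-furo[2,3-h]chromene-9-carboxylate
Product: 15 (2S,8S,9S)-5,9-bis(benzyloxy)-2,8-bis[4-(benzyloxy)phenyl]-8-methoxy-3,4,8,9-tetrahydro-2H-furo[2,3-h]chromene-9-carboxylic acid
Conditions: LiOH·H2O, THF/MeOH/H2O, 50 °C; then 1 M HCl to pH 4, 0 °C
Reagents that add atoms: lithium hydroxide, [Li+].[OH-]
Why: Saponification of a methyl ester activated by its α-alkoxy group; ketal, benzyl ethers and all stereocentres are inert to hydroxide, and the cold, weakly acidic work-up spares the methyl ketal.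

Step 11
Reactants: 16 3,5-bis(benzyloxy)phenol
Product: 17 3,5-bis(benzyloxy)-2-bromophenol
Conditions: NBS (1.0 equiv), CH2Cl2, −78 → −20 °C
Reagents that add atoms: N-bromosuccinimide, O=C1CCC(=O)N1Br
Why: Electrophilic aromatic bromination, directed ortho to the hydroxyl in a non-polar solvent at low temperature (two equivalent ortho positions); any 4-bromo isomer would be removed by chromatography.

Step 12
Reactants: 17 3,5-bis(benzyloxy)-2-bromophenol
Product: 20 3,5-bis(benzyloxy)-2-(trimethylsilyl)phenyl trifluoromethanesulfonate, via aryl silyl ether 18 (not isolated), via lithium phenoxide 19 (not isolated)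
Conditions: HMDS, THF, 65 °C, evaporate; n-BuLi, THF, −78 °C; Tf2O, −78 → 0 °C
Reagents that add atoms: hexamethyldisilazane, C[Si](C)(C)N[Si](C)(C)C; trifluoromethanesulfonic anhydride, O=S(=O)(OS(=O)(=O)C(F)(F)F)C(F)(F)F
Why: O-silylation, bromine–lithium exchange, 1,3 O→C silyl shift (retro-Brook) and O-triflation of the resulting phenoxide, the standard entry to ortho-silyl aryl triflates; the exchange at −78 °C is faster than deprotonation of the benzylic CH2 groups.

Step 13
Reactants: 15 (2S,8S,9S)-5,9-bis(benzyloxy)-2,8-bis[4-(benzyloxy)phenyl]-8-methoxy-3,4,8,9-tetrahydro-2H-furo[2,3-h]chromene-9-carboxylic acid; 20 3,5-bis(benzyloxy)-2-(trimethylsilyl)phenyl trifluoromethanesulfonate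
Product: 23 hexabenzyl ether of 24 (benzyl on O3/O5/O7/ring B O4′/flavan O5/ring E O4′), via aryne 21 (not isolated), via ortho-acyl phenol 22 (not isolated)
Conditions: 20 (1.5 equiv), CsF (4 equiv), THF, 125 °C (sealed tube); cool to rt; then CSA (excess over fluoride), CH2Cl2, 40 °C
Reagents that add atoms: none
Why: Fluoride turns 20 into 3,5-bis(benzyloxy)benzyne 21; the cesium carboxylate of 15, the only nucleophile left now that every hydroxyl is capped, adds to the aryne carbon remote from the flanking benzyloxy group (C8a–O1), and the aryl anion formed beside that benzyloxy group attacks the ester carbonyl through a four-membered alkoxide that opens to the ortho-acyl phenoxide of 22 (C4–C4a). The closest known reaction is the CsF-mediated insertion of arynes into the C–O bond of carboxylic acids in hot THF, which is also known with a follow-up ring closure by the new phenoxide (chromanones from unsaturated acids). Camphorsulfonic acid then protonates the phenoxide and ionises the C2 methyl ketal to an oxocarbenium ion stabilised by the furan oxygen and the 4-benzyloxyphenyl ring, and the phenol oxygen closes ring C on it in a 6-exo-trig mode (O1–C2). The new stereocentre C2 is controlled by C3: the tether C3–C4–C4a can deliver O1 only to the furan face that carries C4, so only the cis-fused ketal forms and either C2 epimer of 15 converges. The step needs regioselective aryne addition, secured by the benzyloxy group of 21 next to the triple bond (oxygen adds meta, carbon ortho to it), and it needs the aryl anion to escape protonation, which is why the tertiary hydroxyl was benzylated and an aprotic solvent is used.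

Step 14
Reactants: 23 hexabenzyl ether of 24
Product: 24 CNP0208300.2
Conditions: H2 (1 atm), Pd(OH)2/C, THF/MeOH, rt
Reagents that add atoms: none
Why: Hydrogenolysis of five aryl benzyl ethers and the tertiary alkyl benzyl ether; under neutral conditions at 1 atm the diaryl ketal, the flavan C2–O bond and the hydrogen-bonded C4 carbonyl should survive, and no stereocentre is touched.

**Compound list**

1 | (S)-naringenin, (2S)-5,7-dihydroxy-2-(4-hydroxyphenyl)chroman-4-one | O=C1C[C@@H](c2ccc(O)cc2)Oc2cc(O)cc(O)c21 | starting material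
2 | (2S)-5-hydroxy-7-(methoxymethoxy)-2-[4-(methoxymethoxy)phenyl]chroman-4-one | O=C1C[C@@H](c2ccc(OCOC)cc2)Oc2cc(OCOC)cc(O)c21 | intermediate
3 | ethyl (2S)-7-(methoxymethoxy)-2-[4-(methoxymethoxy)phenyl]-4-oxochroman-5-yl carbonate (not isolated) | O=C1C[C@@H](c2ccc(OCOC)cc2)Oc2cc(OCOC)cc(OC(=O)OCC)c21 | intermediate
4 | (2S)-7-(methoxymethoxy)-2-[4-(methoxymethoxy)phenyl]chroman-5-ol | C1C[C@@H](c2ccc(OCOC)cc2)Oc2cc(OCOC)cc(O)c21 | intermediate
5 | (2S)-5-(benzyloxy)-7-(methoxymethoxy)-2-[4-(methoxymethoxy)phenyl]chromane | C1C[C@@H](c2ccc(OCOC)cc2)Oc2cc(OCOC)cc(OCc3ccccc3)c21 | intermediate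
6 | (2S)-5-(benzyloxy)-2-(4-hydroxyphenyl)chroman-7-ol | C1C[C@@H](c2ccc(O)cc2)Oc2cc(O)cc(OCc3ccccc3)c21 | intermediate
7 | 1-[4-(benzyloxy)phenyl]ethan-1-one | CC(=O)c1ccc(OCc2ccccc2)cc1 | starting material
8 | methyl 3-[4-(benzyloxy)phenyl]-3-oxopropanoate | COC(=O)CC(=O)c1ccc(OCc2ccccc2)cc1 | intermediate
9 | methyl 3-[4-(benzyloxy)phenyl]-2-diazo-3-oxopropanoate | COC(=O)C(=[N+]=[N-])C(=O)c1ccc(OCc2ccccc2)cc1 | intermediate
10 | methyl 3-[4-(benzyloxy)phenyl]-2,3-dioxopropanoate | COC(=O)C(=O)C(=O)c1ccc(OCc2ccccc2)cc1 | intermediate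
11 | methyl (2S)-2-[(2S)-5-(benzyloxy)-7-hydroxy-2-(4-hydroxyphenyl)chroman-8-yl]-3-[4-(benzyloxy)phenyl]-2-hydroxy-3-oxopropanoate (not isolated) | Oc3cc(OCc5ccccc5)c4c(c3[C@](C(=O)c6ccc(OCc5ccccc5)cc6)(C(=O)OC)O)O[C@H](c1ccc(O)cc1)CC4 | intermediate
12 | methyl (2S,8S,9S)-5-(benzyloxy)-8-[4-(benzyloxy)phenyl]-8,9-dihydroxy-2-(4-hydroxyphenyl)-3,4,8,9-tetrahydro-2H-furo[2,3-h]chromene-9-carboxylate (hemiketal, C8 anomers equilibrate, not isolated) | O[C@@]2(c3ccc(OCc5ccccc5)cc3)Oc3cc(OCc5ccccc5)c4c(c3[C@]2(C(=O)OC)O)O[C@H](c1ccc(O)cc1)CC4 | intermediate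
13 | methyl (2S,8S,9S)-5-(benzyloxy)-8-[4-(benzyloxy)phenyl]-9-hydroxy-2-(4-hydroxyphenyl)-8-methoxy-3,4,8,9-tetrahydro-2H-furo[2,3-h]chromene-9-carboxylate | CO[C@@]2(c3ccc(OCc5ccccc5)cc3)Oc3cc(OCc5ccccc5)c4c(c3[C@]2(C(=O)OC)O)O[C@H](c1ccc(O)cc1)CC4 | intermediate
14 | methyl (2S,8S,9S)-5,9-bis(benzyloxy)-2,8-bis[4-(benzyloxy)phenyl]-8-methoxy-3,4,8,9-tetrahydro-2H-furo[2,3-h]chromene-9-carboxylate | CO[C@@]2(c3ccc(OCc5ccccc5)cc3)Oc3cc(OCc5ccccc5)c4c(c3[C@]2(C(=O)OC)OCc5ccccc5)O[C@H](c1ccc(OCc5ccccc5)cc1)CC4 | intermediate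
15 | (2S,8S,9S)-5,9-bis(benzyloxy)-2,8-bis[4-(benzyloxy)phenyl]-8-methoxy-3,4,8,9-tetrahydro-2H-furo[2,3-h]chromene-9-carboxylic acid | CO[C@@]2(c3ccc(OCc5ccccc5)cc3)Oc3cc(OCc5ccccc5)c4c(c3[C@]2(C(=O)O)OCc5ccccc5)O[C@H](c1ccc(OCc5ccccc5)cc1)CC4 | intermediate
16 | 3,5-bis(benzyloxy)phenol | Oc1cc(OCc2ccccc2)cc(OCc2ccccc2)c1 | starting material
17 | 3,5-bis(benzyloxy)-2-bromophenol | Oc1cc(OCc2ccccc2)cc(OCc2ccccc2)c1Br | intermediate
18 | [3,5-bis(benzyloxy)-2-bromophenoxy]trimethylsilane (not isolated) | C[Si](C)(C)Oc1cc(OCc2ccccc2)cc(OCc2ccccc2)c1Br | intermediate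
19 | lithium 3,5-bis(benzyloxy)-2-(trimethylsilyl)phenoxide (not isolated) | [Li+].[O-]c1cc(OCc2ccccc2)cc(OCc2ccccc2)c1[Si](C)(C)C | intermediate
20 | 3,5-bis(benzyloxy)-2-(trimethylsilyl)phenyl trifluoromethanesulfonate | C[Si](C)(C)c1c(OS(=O)(=O)C(F)(F)F)cc(OCc2ccccc2)cc1OCc1ccccc1 | intermediate
21 | 3,5-bis(benzyloxy)benzyne (not isolated) | C1#CC(OCc2ccccc2)=CC(OCc2ccccc2)=C1 | intermediate
22 | [(2S,8S,9R)-5,9-bis(benzyloxy)-2,8-bis[4-(benzyloxy)phenyl]-8-methoxy-3,4,8,9-tetrahydro-2H-furo[2,3-h]chromen-9-yl][2,4-bis(benzyloxy)-6-hydroxyphenyl]methanone (not isolated) | CO[C@@]2(c3ccc(OCc5ccccc5)cc3)Oc3cc(OCc5ccccc5)c4c(c3[C@]2(C(=O)c6c(O)cc(OCc5ccccc5)cc6OCc5ccccc5)OCc5ccccc5)O[C@H](c1ccc(OCc5ccccc5)cc1)CC4 | intermediate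
23 | hexabenzyl ether of 24: (2R,3R)-3,5,7-tris(benzyloxy)-2-[4-(benzyloxy)phenyl]chroman-4-one, cis-fused through C2–O–flavan C7 and C3–flavan C8 to (2S)-5-(benzyloxy)-2-[4-(benzyloxy)phenyl]chromane | O=C1c2c(OCc5ccccc5)cc(OCc5ccccc5)cc2O[C@@]2(c3ccc(OCc5ccccc5)cc3)Oc3cc(OCc5ccccc5)c4c(c3[C@@]12OCc5ccccc5)O[C@H](c1ccc(OCc5ccccc5)cc1)CC4 | intermediate
24 | CNP0208300.2: (2R,3R)-3,5,7-trihydroxy-2-(4-hydroxyphenyl)chroman-4-one, cis-fused through C2–O–flavan C7 and C3–flavan C8 to (2S)-5-hydroxy-2-(4-hydroxyphenyl)chromane | O=C1c2c(O)cc(O)cc2O[C@@]2(c3ccc(O)cc3)Oc3cc(O)c4c(c3[C@@]12O)O[C@H](c1ccc(O)cc1)CC4 | target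

**Step count and risks**

Total: 14 steps. Longest linear sequence: 9 steps (steps 1, 2, 3, 4, 8, 9, 10, 13, 14).

Steps most likely to fail:

1. Step 8 (bears the label). The arene may add to the wrong face of the central carbonyl if the chelate is partly formed through the aryl ketone instead of the ester, or if an uncatalysed background addition competes. Attack through flavan C6 instead of C8 is also possible. One calibration run settles the choice of ligand enantiomer. The fallback fixes the site by halogen–metal exchange and leaves C3 to separation. It sets out from 5 and returns at 13. N-Bromosuccinimide should brominate 5 at flavan C8, as 5,7-dialkoxyflavans do, to give (2S)-5-(benzyloxy)-8-bromo-7-(methoxymethoxy)-2-[4-(methoxymethoxy)phenyl]chromane F1. Bromine–lithium exchange with n-BuLi at −78 °C gives the 8-lithio flavan F2. Inverse addition of F2 to the central carbonyl of 10 should give methyl 2-[(2S)-5-(benzyloxy)-7-(methoxymethoxy)-2-[4-(methoxymethoxy)phenyl]chroman-8-yl]-3-[4-(benzyloxy)phenyl]-2-hydroxy-3-oxopropanoate F3 as both C3 epimers. HCl in methanol then removes both acetals and converts the freed keto phenol into the methyl ketals 13 and its (2S,8R,9R)-diastereomer F4. These are separated by chromatography, since the flavan centre makes them diastereomers.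

2. Step 13. The aryl anion may be protonated before it reaches the hindered, fully substituted acyl carbon, which would stop the sequence at the aryl ester. Prolonged heating with fluoride could also degrade the substrate, and excess aryne could arylate the product phenoxide. The fallback builds the same C4–C4a bond with an aryllithium. It sets out from 14 and returns at 22, which closes to 23 under the same acid. iBu2AlH at −78 °C should reduce the α-alkoxy ester of 14 to (2S,8S,9R)-5,9-bis(benzyloxy)-2,8-bis[4-(benzyloxy)phenyl]-8-methoxy-3,4,8,9-tetrahydro-2H-furo[2,3-h]chromene-9-carbaldehyde F5. Bromophenol 17 is converted with MOMCl and iPr2NEt into 1,5-bis(benzyloxy)-2-bromo-3-(methoxymethoxy)benzene F6, and bromine–lithium exchange gives [2,4-bis(benzyloxy)-6-(methoxymethoxy)phenyl]lithium F7. Addition of F7 to F5 gives the secondary alcohol F8 as a mixture of carbinol epimers, and the periodinane DMP oxidises it to the aryl ketone F9. HCl in methanol/CH2Cl2 cleaves the aryl acetal to 22 and effects the ketal exchange to 23.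

3. Step 9. Alkylation of the tertiary alkoxide, which sits between the ester, the fused arene and the fully substituted ketal carbon, may stall after the phenol has reacted. The fallback masks the hydroxyl as a silyl ether made under non-basic conditions and removes it in the acid stage of the aryne step. It sets out from 13 and returns at 24. K2CO3 and BnBr in acetone benzylate only the phenol to give methyl (2S,8S,9S)-5-(benzyloxy)-2,8-bis[4-(benzyloxy)phenyl]-9-hydroxy-8-methoxy-3,4,8,9-tetrahydro-2H-furo[2,3-h]chromene-9-carboxylate F10. LiOH hydrolyses this less hindered hydroxy ester to the hydroxy acid F11. N,O-Bis(trimethylsilyl)acetamide converts both OH groups into the trimethylsilyl ester and ether F12, so that no proton donor remains. Under the conditions of step 13, fluoride frees the carboxylate for the aryne insertion, and the acid stage removes the silyl ether and closes ring C to the pentabenzyl ether with free 3-OH F13. Hydrogenolysis as in step 14 gives 24.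

**Further compounds**

F1 | step 8 | (2S)-5-(benzyloxy)-8-bromo-7-(methoxymethoxy)-2-[4-(methoxymethoxy)phenyl]chromane | C1C[C@@H](c2ccc(OCOC)cc2)Oc2c(Br)c(OCOC)cc(OCc3ccccc3)c21
F2 | step 8 | [(2S)-5-(benzyloxy)-7-(methoxymethoxy)-2-[4-(methoxymethoxy)phenyl]chroman-8-yl]lithium | C1C[C@@H](c2ccc(OCOC)cc2)Oc2c([Li])c(OCOC)cc(OCc3ccccc3)c21
F3 | step 8 | methyl 2-[(2S)-5-(benzyloxy)-7-(methoxymethoxy)-2-[4-(methoxymethoxy)phenyl]chroman-8-yl]-3-[4-(benzyloxy)phenyl]-2-hydroxy-3-oxopropanoate (both C3 epimers) | COCOc3cc(OCc5ccccc5)c4c(c3C(C(=O)c6ccc(OCc5ccccc5)cc6)(C(=O)OC)O)O[C@H](c1ccc(OCOC)cc1)CC4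
F4 | step 8 | methyl (2S,8R,9R)-5-(benzyloxy)-8-[4-(benzyloxy)phenyl]-9-hydroxy-2-(4-hydroxyphenyl)-8-methoxy-3,4,8,9-tetrahydro-2H-furo[2,3-h]chromene-9-carboxylate | CO[C@]2(c3ccc(OCc5ccccc5)cc3)Oc3cc(OCc5ccccc5)c4c(c3[C@@]2(C(=O)OC)O)O[C@H](c1ccc(O)cc1)CC4
F5 | step 13 | (2S,8S,9R)-5,9-bis(benzyloxy)-2,8-bis[4-(benzyloxy)phenyl]-8-methoxy-3,4,8,9-tetrahydro-2H-furo[2,3-h]chromene-9-carbaldehyde | CO[C@@]2(c3ccc(OCc5ccccc5)cc3)Oc3cc(OCc5ccccc5)c4c(c3[C@]2(C=O)OCc5ccccc5)O[C@H](c1ccc(OCc5ccccc5)cc1)CC4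
F6 | step 13 | 1,5-bis(benzyloxy)-2-bromo-3-(methoxymethoxy)benzene | COCOc1cc(OCc2ccccc2)cc(OCc2ccccc2)c1Br
F7 | step 13 | [2,4-bis(benzyloxy)-6-(methoxymethoxy)phenyl]lithium | [Li]c1c(OCOC)cc(OCc2ccccc2)cc1OCc1ccccc1
F8 | step 13 | secondary alcohol from F5 and F7: [2,4-bis(benzyloxy)-6-(methoxymethoxy)phenyl] carbinol on C9 of the furan-fused flavan (both carbinol epimers) | CO[C@@]2(c3ccc(OCc5ccccc5)cc3)Oc3cc(OCc5ccccc5)c4c(c3[C@]2(C(O)c6c(OCOC)cc(OCc5ccccc5)cc6OCc5ccccc5)OCc5ccccc5)O[C@H](c1ccc(OCc5ccccc5)cc1)CC4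
F9 | step 13 | methoxymethyl ether of 22: [2,4-bis(benzyloxy)-6-(methoxymethoxy)phenyl] ketone on C9 of the furan-fused flavan | CO[C@@]2(c3ccc(OCc5ccccc5)cc3)Oc3cc(OCc5ccccc5)c4c(c3[C@]2(C(=O)c6c(OCOC)cc(OCc5ccccc5)cc6OCc5ccccc5)OCc5ccccc5)O[C@H](c1ccc(OCc5ccccc5)cc1)CC4
F10 | step 9 | methyl (2S,8S,9S)-5-(benzyloxy)-2,8-bis[4-(benzyloxy)phenyl]-9-hydroxy-8-methoxy-3,4,8,9-tetrahydro-2H-furo[2,3-h]chromene-9-carboxylate | CO[C@@]2(c3ccc(OCc5ccccc5)cc3)Oc3cc(OCc5ccccc5)c4c(c3[C@]2(C(=O)OC)O)O[C@H](c1ccc(OCc5ccccc5)cc1)CC4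
F11 | step 9 | (2S,8S,9S)-5-(benzyloxy)-2,8-bis[4-(benzyloxy)phenyl]-9-hydroxy-8-methoxy-3,4,8,9-tetrahydro-2H-furo[2,3-h]chromene-9-carboxylic acid | CO[C@@]2(c3ccc(OCc5ccccc5)cc3)Oc3cc(OCc5ccccc5)c4c(c3[C@]2(C(=O)O)O)O[C@H](c1ccc(OCc5ccccc5)cc1)CC4
F12 | step 9 | trimethylsilyl (2S,8S,9S)-5-(benzyloxy)-2,8-bis[4-(benzyloxy)phenyl]-8-methoxy-9-[(trimethylsilyl)oxy]-3,4,8,9-tetrahydro-2H-furo[2,3-h]chromene-9-carboxylate | CO[C@@]2(c3ccc(OCc5ccccc5)cc3)Oc3cc(OCc5ccccc5)c4c(c3[C@]2(C(=O)O[Si](C)(C)C)O[Si](C)(C)C)O[C@H](c1ccc(OCc5ccccc5)cc1)CC4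
F13 | step 9 | pentabenzyl ether of 24 with free 3-OH (benzyl on O5/O7/ring B O4′/flavan O5/ring E O4′) | O=C1c2c(OCc5ccccc5)cc(OCc5ccccc5)cc2O[C@@]2(c3ccc(OCc5ccccc5)cc3)Oc3cc(OCc5ccccc5)c4c(c3[C@@]12O)O[C@H](c1ccc(OCc5ccccc5)cc1)CC4
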